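**Plan**
- Numbering: caryophyllane C1–C15 (ring A cyclobutane, ring B nine-membered ring, C8 the spiro carbinol carbon, C13 its CH2). C7' is the isobutyl-bearing methine. Ring D carbons are C1' (on C7'), C2' (bears the ring C oxygen), C3'/C5' (CMe2) and C4'/C6' (C=O).
- Cuts, in retrosynthetic order: C3=C4/C5–OH back to a 4,5-epoxide; then the O–C2' bond of ring C; then C13–C7' and C1'–C2' together. This leaves an iodohydrin of (−)-caryophyllene oxide and an open-chain enone diketo ester.
- Enabling feature: C7' is β and C1' is α to the C6' carbonyl, C2' is an acyl carbon further along the same chain, and C3' and C5' are quaternary. A C13 radical adding at C7' therefore leaves C1' as the only enolisable carbon, and its enolate can only close ring D on C2', as in a polyketide Claisen cyclisation.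
- Forward: rings A and B come intact from the chiral pool. The chain is built in three steps from the dimethylketene dimer. One flask joins the halves and closes ring D; ring C closes next; the allylic alcohol is unmasked last.
- Stereochemistry: C1, C9 and C5 come from (−)-caryophyllene oxide. C8 comes from peripheral epoxidation of C8=C13, and its C–O bond is never broken afterwards. C7' comes from a chiral magnesium Lewis acid chelated by the C4'/C6' diketone. The 3Z alkene comes from a syn-elimination of the epoxide.

Key step: step 6

Assumption: the (3aR,8aS)-configured ligand is taken to leave the Si face of C7' open in the tetrahedral magnesium chelate; the sense of induction on this new template has to be checked, and the antipodal ligand is equally available.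

Step 1
Reactants: 1 2,2,4,4-tetramethylcyclobutane-1,3-dione
Product: 2 methyl 2,2,4-trimethyl-3-oxopentanoate
Conditions: NaOMe (5 mol %), MeOH, reflux
Reagents that add atoms: methanol, CO
Why: Strain-releasing retro-Claisen ring opening, in which methoxide adds to one carbonyl of the non-enolisable four-membered 1,3-dione, the ring C–C bond breaks to a ketone enolate and methanol protonates it; no stereocenter is formed.

Step 2
Reactants: 3 (E)-5-methylhex-2-enoic acid
Product: 4 (E)-5-methylhex-2-enoyl chloride
Conditions: (COCl)2, DMF (cat.), CH2Cl2, 0 °C to rt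
Reagents that add atoms: oxalyl chloride, O=C(Cl)C(=O)Cl
Why: Vilsmeier-type acid chloride formation under essentially neutral conditions, which leaves the E alkene in place.

Step 3
Reactants: 2 methyl 2,2,4-trimethyl-3-oxopentanoate; 4 (E)-5-methylhex-2-enoyl chloride
Product: 6 methyl (E)-2,2,4,4,9-pentamethyl-3,5-dioxodec-6-enoate, via lithium enolate 5 (not isolated)
Conditions: LiN(iPr)2, Et2O, −78 to 0 °C; then 4, −78 °C to rt
Reagents that add atoms: none
Why: C-acylation (crossed Claisen type) of a preformed, fully substituted lithium ketone enolate by an acid chloride in a weakly coordinating solvent, a reaction known for this very enolate with simple acid chlorides; the product has no 1,3-dicarbonyl proton, so it cannot be deprotonated or acylated again, and no stereocenter is formed.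

Step 4
Reactants: 7 (−)-caryophyllene oxide, (1R,4R,5R,9S)-4,5-epoxycaryophyll-8(13)-ene
Product: 8 (1R,4R,5R,8R,9S)-4,5:8,13-diepoxycaryophyllane
Conditions: mCPBA, CH2Cl2, 0 °C
Reagents that add atoms: mCPBA, O=C(OO)c1cccc(Cl)c1
Why: Prilezhaev epoxidation of the only remaining alkene; ring B screens the inner face of C8=C13, and in the conformer that turns C13 to the side of H-9 the peracid should reach C8 from the periphery on the side of H-1, which sets C8 as 8R with the oxygen where ring C needs it.

Step 5
Reactants: 8 (1R,4R,5R,8R,9S)-4,5:8,13-diepoxycaryophyllane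
Product: 9 (1R,4R,5R,8R,9S)-4,5-epoxy-13-iodocaryophyllan-8-ol
Conditions: LiI (1.1 equiv), AcOH (1.1 equiv), THF, 0 °C
Reagents that add atoms: lithium iodide, [Li+].[I-]
Why: Acid-assisted SN2 halohydrin formation in which iodide attacks the unhindered primary C13, so the C8–O bond and the C8 configuration are untouched, while the trisubstituted 4,5-epoxide, whose backside trajectories run through ring B, should react more slowly.

Step 6
Reactants: 9 (1R,4R,5R,8R,9S)-4,5-epoxy-13-iodocaryophyllan-8-ol; 6 methyl (E)-2,2,4,4,9-pentamethyl-3,5-dioxodec-6-enoate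
Product: 11 (1R,4R,5R,8S,9S)-13-[(1R)-1-(2-hydroxy-3,3,5,5-tetramethyl-4,6-dioxocyclohex-1-en-1-yl)-3-methylbutyl]-4,5-epoxycaryophyllan-8-ol, via keto ester adduct 10 (not isolated)
Conditions: 6 (3 equiv), Mg(NTf2)2 (30 mol %), (3aR,3a'R,8aS,8a'S)-2,2'-(cyclopropane-1,1-diyl)bis(3a,8a-dihydro-8H-indeno[1,2-d]oxazole) (33 mol %), CH2Cl2, −78 °C; (Me3Si)3SiH (slow addition), Et3B (cat.)/air; then KN(SiMe3)2 (excess), THF, −78 °C to rt; AcOH quench
Reagents that add atoms: none
Why: Proposed new method: the silyl radical takes iodine from 9 and the primary C13 radical adds in a Giese addition to C7' of 6, which is activated and held s-cis as the six-membered chelate of its C4' and C6' carbonyl oxygens on the chiral magnesium Lewis acid, hydrogen transfer from the silane then giving 10 and carrying the chain. In the same flask KN(SiMe3)2 removes the O–H and a C1'–H proton, and the C1' enolate attacks the ester carbon C2' and expels methoxide (Dieckmann condensation), the irreversible deprotonation of the triketone pulling any O-acylated material through to 11. The closest known reaction types are the chiral Lewis acid controlled radical conjugate addition to chelating alpha'-hydroxy enones and N-enoyl imides and the base-induced closure of methyl 2,2,4,4-tetramethyl-3,5-dioxohexanoate to syncarpic acid; new are the non-enolisable 1,3-diketone as chelating template and the coupling of the two events. Ring D is the only ring closed and it closes in the favoured 6-(enolendo)-exo-trig mode, helped by the two gem-dimethyl groups. C7' is the only new stereocenter (C1' is not stereogenic because ring D is symmetric) and it is set by the ligand, which should screen the Re face of C7' so that C13 arrives on the Si face and gives 7'R, while C8 and the other terpene centers are not touched. The step needs addition to outrun hydrogen transfer to the C13 radical (excess chelated 6, slow silane addition), an inert 4,5-epoxide (no acid, low temperature) and a single enolisation site, which the quaternary C3' and C5' secure; complete double deprotonation also removes the electrophilic C6' ketone before the C8 alkoxide could cleave the diketone.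

Step 7
Reactants: 11 (1R,4R,5R,8S,9S)-13-[(1R)-1-(2-hydroxy-3,3,5,5-tetramethyl-4,6-dioxocyclohex-1-en-1-yl)-3-methylbutyl]-4,5-epoxycaryophyllan-8-ol
Product: 13 (1R,4R,5R,8S,9S,7'R)-4,5-epoxy spiro pyran (rings A to D complete, C8 spiro between rings B and C, 4,5-epoxide in place of the allylic alcohol), via enol tosylate 12 (not isolated)
Conditions: TsCl (1.1 equiv), Et3N (3 equiv), DMAP (20 mol %), CH2Cl2, 0 to 40 °C
Reagents that add atoms: none
Why: The acidic ring D enol is O-sulfonylated selectively (the tertiary alcohol is inert to TsCl) and the C8 hydroxyl then displaces tosylate by DMAP-assisted intramolecular addition–elimination at the vinylogous sulfonate carbon (vinylogous esterification, 6-endo-trig), so ring C closes without breaking the C8–O bond and C8 keeps its configuration; ring D of 11 is symmetric, so sulfonylation at either flanking oxygen leads to the same product.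

Step 8
Reactants: 13 (1R,4R,5R,8S,9S,7'R)-4,5-epoxy spiro pyran
Product: 14 Tomentodione O, (1R,3Z,5R,8S,9S,7'R)
Conditions: 2,2,6,6-tetramethylpiperidine, n-BuLi, then Et2AlCl, toluene, 0 °C; then 13, 0 °C to rt; aqueous work-up
Reagents that add atoms: none
Why: Aluminium amide promoted isomerisation of an epoxide to an allylic alcohol by syn-elimination, in which aluminium binds the oxirane oxygen, the tertiary C4–O bond breaks and the amide takes the syn proton from the carbon that is cis to the oxirane hydrogen H-5, that is C3 and not C12, the rotation that brings H-3 syn to oxygen placing C2 cis to C5 and leading to the less strained 3Z alkene, while the C5–O bond is untouched and C5 stays R.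

**Compound list**
1 | 2,2,4,4-tetramethylcyclobutane-1,3-dione | CC1(C)C(=O)C(C)(C)C1=O | starting material
2 | methyl 2,2,4-trimethyl-3-oxopentanoate | COC(=O)C(C)(C)C(=O)C(C)C | intermediate
3 | (E)-5-methylhex-2-enoic acid | CC(C)C/C=C/C(=O)O | starting material
4 | (E)-5-methylhex-2-enoyl chloride | CC(C)C/C=C/C(=O)Cl | intermediate
5 | lithium enolate of 2 (not isolated) | COC(=O)C(C)(C)C([O-])=C(C)C.[Li+] | intermediate
6 | methyl (E)-2,2,4,4,9-pentamethyl-3,5-dioxodec-6-enoate | COC(=O)C(C)(C)C(=O)C(C)(C)C(=O)/C=C/CC(C)C | intermediate
7 | (−)-caryophyllene oxide | C[C@@]12CC[C@@H]3[C@H](CC3(C)C)C(=C)CC[C@H]1O2 | starting material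
8 | (8R)-4,5:8,13-diepoxycaryophyllane | C[C@@]12CC[C@@H]3[C@H](CC3(C)C)[C@]4(CC[C@H]1O2)CO4 | intermediate
9 | (8R)-4,5-epoxy-13-iodocaryophyllan-8-ol | C[C@@]12CC[C@@H]3[C@H](CC3(C)C)[C@](O)(CC[C@H]1O2)CI | intermediate
10 | methyl (7R)-7-[(8S)-4,5-epoxy-8-hydroxycaryophyllan-13-yl]-2,2,4,4,9-pentamethyl-3,5-dioxodecanoate (not isolated) | C[C@@]12CC[C@@H]3[C@H](CC3(C)C)[C@](O)(CC[C@H]1O2)C[C@@H](CC(C)C)CC(=O)C(C)(C)C(=O)C(C)(C)C(=O)OC | intermediate
11 | (8S,7'R)-hydroxy triketone, drawn as ring D enol | C[C@@]12CC[C@@H]3[C@H](CC3(C)C)[C@](O)(CC[C@H]1O2)C[C@@H](CC(C)C)C4=C(O)C(C)(C)C(=O)C(C)(C)C4=O | intermediate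
12 | enol tosylate of 11 (not isolated) | C[C@@]12CC[C@@H]3[C@H](CC3(C)C)[C@](O)(CC[C@H]1O2)C[C@@H](CC(C)C)C4=C(OS(=O)(=O)c5ccc(C)cc5)C(C)(C)C(=O)C(C)(C)C4=O | intermediate
13 | (8S,7'R)-4,5-epoxy spiro pyran | C[C@@]12CC[C@@H]3[C@H](CC3(C)C)[C@]4(CC[C@H]1O2)C[C@@H](CC(C)C)C5=C(O4)C(C)(C)C(=O)C(C)(C)C5=O | intermediate
14 | Tomentodione O | C/C1=C/C[C@@H]2[C@H](CC2(C)C)[C@]2(CC[C@H]1O)C[C@@H](CC(C)C)C1=C(O2)C(C)(C)C(=O)C(C)(C)C1=O | target

**Step count**
Total steps: 8. Longest linear sequence: 5 (steps 4, 5, 6, 7, 8; the branch 1, 3, 6, 7, 8 is equally long).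

**Steps most likely to fail**

Step 6.
- Hydrogen transfer from the silane to the C13 radical may outrun its addition to the β-substituted enone.
- The neutral diketone may hold magnesium too loosely for useful facial discrimination at C7'.
- In the base stage, cleavage of the non-enolisable diketone by the C8 alkoxide may compete with ring closure.

The fallback uses known chemistry, sets out from 7 and comes back at 13. Commercial syncarpic acid and isovaleraldehyde are condensed (Knoevenagel condensation, catalytic ethylenediammonium diacetate) to the oxadiene 2,2,4,4-tetramethyl-6-(3-methylbutylidene)cyclohexane-1,3,5-trione F1. The C8=C13 alkene of 7 traps it as it forms in an inverse electron demand hetero-Diels–Alder reaction. C13–C7' and C8–O then form together on the open face of the alkene, and the C7' epimers are separated by chromatography.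

Step 8.
- The amide may take a proton from C12 instead of C3.
- The elimination may pass through the rotamer that leads to the E alkene.
- The Lewis acid may ionise the tertiary C8–O bond of the vinylogous ester.

The fallback sets out from 13 and comes back at 14. Homolytic opening of the epoxide by trivalent titanium (Ti(C5H5)2Cl made from Ti(C5H5)2Cl2 and Mn dust, THF), with loss of a C12 hydrogen, gives the exocyclic allylic alcohol F2. Dess–Martin oxidation gives the alpha-methylene ketone F3. RhCl3·3H2O in hot ethanol moves the alkene into the conjugated endocyclic position and gives the ring-cis (3Z)-enone F4. Corey–Bakshi–Shibata reduction with the (S)-methyl oxazaborolidine and BH3·SMe2 sets 5R under reagent control and gives 14.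

Step 4.
- Facial selectivity at C8=C13 may be poor or reversed, because ring B is flexible and both orientations of C13 are populated.

The fallback sets out from 7 and comes back at 8. Ozonolysis of C8=C13 (O3, CH2Cl2, −78 °C, then Me2S) gives the C8 ketone kobusone F5. Corey–Chaykovsky methylenation (Me3SI, NaH, DMSO/THF) then delivers CH2 rather than oxygen from the periphery, so the oxygen ends on the face opposite to the one a peracid serves.

**Further compounds**
F1 | step 6 | 2,2,4,4-tetramethyl-6-(3-methylbutylidene)cyclohexane-1,3,5-trione | CC(C)CC=C1C(=O)C(C)(C)C(=O)C(C)(C)C1=O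
F2 | step 8 | exocyclic allylic alcohol, 4(12)-en-5R-ol isomer of 14 | C=C1CC[C@@H]2[C@H](CC2(C)C)[C@]2(CC[C@H]1O)C[C@@H](CC(C)C)C1=C(O2)C(C)(C)C(=O)C(C)(C)C1=O
F3 | step 8 | alpha-methylene ketone, 4(12)-en-5-one | C=C1CC[C@@H]2[C@H](CC2(C)C)[C@]2(CCC1=O)C[C@@H](CC(C)C)C1=C(O2)C(C)(C)C(=O)C(C)(C)C1=O
F4 | step 8 | (3Z)-enone, 3-en-5-one | C/C1=C/C[C@@H]2[C@H](CC2(C)C)[C@]2(CCC1=O)C[C@@H](CC(C)C)C1=C(O2)C(C)(C)C(=O)C(C)(C)C1=O
F5 | step 4 | kobusone | C[C@@]12CC[C@@H]3[C@H](CC3(C)C)C(=O)CC[C@H]1O2
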